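The vessel is closed, stirred and isothermal, and in it a catalyst cycles through its forms while the protic impurity consumes the same partner.

starting material 0.050 M; partner 0.0600 M; protic impurity 0.0500 M; free catalyst 7.5 mM

    partner + free catalyst ⇌ catalyst intermediate A (K1 = 1300 L mol⁻¹, k1 = 1.4 L mol⁻¹ s⁻¹)
    starting material + catalyst intermediate A → catalyst intermediate B (k2 = 1.5 L mol⁻¹ s⁻¹)
    catalyst intermediate B → by-product + catalyst intermediate C (k3 = 0.076 s⁻¹)
    catalyst intermediate C → free catalyst + product (k4 = 0.092 s⁻¹)
    partner + protic impurity → quenched reagent (k5 = 0.079 L mol⁻¹ s⁻¹)

- the form that holds most of the catalyst when 50% of the starting material are converted (free catalyst / catalyst intermediate B / catalyst intermediate C / catalyst intermediate A)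
- its share of the catalyst then
- factor on the rate of making product when 50% of the starting material are converted if free catalyst is charged twice over
- factor on the rate when 50% of the starting material are converted if free catalyst is charged at 40 mM instead

**The start.** Product starts flat, for it appears at the end of the cycle. The lifetimes of the forms as charged, one over each rate of leaving, sum to 49.3 s, so after a lag of about that length we expect a slope of 0.152 mM s⁻¹. Meanwhile the impurity takes partner at 0.237 mM s⁻¹, faster than that slope, so partner is the amount to watch.

**The bend.** We try 12.0 mM of partner left at 50% conversion. Free catalyst then lives 59.5 s, and the other forms together 50.7 s. Their sum is the round time, the time the catalyst needs for one full cycle at that moment: 110 s. Once the forms are steady, each holds its lifetime over the round time, and the rate is catalyst over round time. The longest wait makes free catalyst the resting state, with 54.0%.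

The mean of the starting and present rates puts this point at 3.78 min. Over that time the quench, on the logarithmic mean of partner, takes 20.7 mM, and intermediate A holds 1.81 mM. The balance then leaves 12.5 mM of partner, close to our trial.

**The level.** Taking the catalyst as free, partner then lives 78.0 s, and the cycle outbids the quench by 4.54. Product should level near 74.1% of the starting material charged, which would make partner the limiting reagent of this flask, although 0.0600 M of it was charged against 0.050 M of starting material.

**Other charges.** As an assumption of our reckoning, we scale the quench down by the charge of catalyst and scale bound partner up by it. With 15.0 mM the round time is 84.7 s, a factor of 2.60. With 40 mM it is 84.0 s, a factor of 7.00. At that rate the conversion would take 52.5 s, less than one round, so this factor rests on forms that may not be steady.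

**The forecast.** The forecast says free catalyst at 52%, with factors 2.4 and 7.1, on the ground that “Binding partner is then the slowest step”.

**The flask.** The simulation reaches 50% at 3.79 min with free catalyst at 51.9% and factors 2.46 and 7.12. The lifetime of intermediate C over its share of 11.0% reads a round time of 98.7 s in this flask, shorter than our 110 s. In the flask charged with 40 mM, where intermediate C holds 14.7%, the same division, which assumes steady forms, stands against our 84.0 s and reads 73.9 s.

(The constants were set for the occasion; the flask was simulated.)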